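A direct plan would close the ε ring by a chiral-acid cation–olefin cyclisation of geranyl phenyl sulfone A1 to (R)-α-cyclogeranyl phenyl sulfone A2, make apo-8'-lycopenal A4 by one Wittig reaction on crocetin dialdehyde A3, and join A2 to A4 at C7=C8 by Julia–Lythgoe olefination. Its weakest steps would be:
- the proton-induced enantioselective monocyclisation ending in proton loss: the C6 configuration and the alkene position (C4=C5, C5=C6 or exocyclic) would both rest on an untested reagent-controlled step that needs over two equivalents of a binaphthol–SnCl4 acid;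
- the addition of lithiated A2 to A4 with benzoylation: a strong base would sit beside the allylic C6–H, and two stereocentres would be made on precious C30 material only to be erased;
- the SmI2 reductive elimination on the C40 skeleton: electron transfer in the presence of an undecaene, with 7E selectivity not assured.

**Plan of the new route**
The retrosynthesis cuts C11=C12 and C11'=C12' (two Wittig reactions on the C10 dialdehyde 14), then C9=C10 (Horner–Wadsworth–Emmons) and C9'–C10' (vinyl Grignard), and last the C6–H bond.
The feature used is the allyl triad C4–C5–C6 of the ε ring: C6, the only stereocentre, is 1,3-related across C5 to C4, so the ε ring is the reductive 1,3-transposition product of a 4-hydroxy β ring.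
The six-membered ring is never closed in the route: it is bought flat (C5=C6) in β-ionone, C4 is oxidised and reduced enantioselectively, and C6 is set afterwards by a retro-ene shift that also fixes the alkene at C4=C5.
No cation–olefin cyclisation, no carbanion next to C6 and no reductive elimination on a polyene occur; the last step is a neutral Wittig reaction of a kind established for ε end groups.

Key step: step 4

Remark: positions are given in carotenoid numbering (ε end unprimed, ψ end primed); pseudoionone 11 is taken as its (3E,5E) isomer, any 5Z material being removed when salt 13 is recrystallised.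

Step 1
Reactants: 1 β-ionone
Product: 2 4-oxo-β-ionone
Conditions: t-BuOOH (70% in water, 5 equiv), Rh2(cap)4 (dirhodium tetracaprolactamate, 1 mol%), K2CO3 (0.5 equiv), CH2Cl2, rt
Reagents that add atoms: tert-butyl hydroperoxide, CC(C)(C)OO
Why: Radical allylic oxidation should attack C4, the only ring methylene allylic to C5=C6, and the mixed peroxide formed there should collapse to the enone, any 5,6-epoxide being removed by chromatography.

Step 2
Reactants: 2 4-oxo-β-ionone
Product: 3 ethyl (2E,4E)-3-methyl-5-(2,6,6-trimethyl-3-oxocyclohex-1-en-1-yl)penta-2,4-dienoate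
Conditions: (EtO)2P(O)CH2CO2Et (1.3 equiv), NaH (1.25 equiv), THF, 0 °C to rt; chromatography
Reagents that add atoms: triethyl phosphonoacetate, CCOC(=O)CP(=O)(OCC)OCC
Why: Horner–Wadsworth–Emmons olefination should take the unhindered side-chain methyl ketone C9 and leave the α-branched ring enone C4 (by analogy with side-chain olefination beside ring enones in the abscisic acid series), giving mainly the 2E ester, with the 2Z isomer removed on silica.

Step 3
Reactants: 3 ethyl (2E,4E)-3-methyl-5-(2,6,6-trimethyl-3-oxocyclohex-1-en-1-yl)penta-2,4-dienoate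
Product: 4 ethyl (2E,4E)-5-[(3S)-3-hydroxy-2,6,6-trimethylcyclohex-1-en-1-yl]-3-methylpenta-2,4-dienoate
Conditions: (R)-2-methyl-CBS-oxazaborolidine (0.2 equiv), catecholborane (1.6 equiv), toluene, −78 to −40 °C; MeOH; aq. NaHCO3
Reagents that add atoms: none
Why: Corey–Bakshi–Shibata reduction of a 2,3-disubstituted cyclohexenone, in which the ketone binds with its large alkenyl flank C5 away from the catalyst, should give the 4S carbinol by 1,2-hydride delivery under the usual model, the conjugated ester being inert to catecholborane at this temperature.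

Step 4
Reactants: 4 ethyl (2E,4E)-5-[(3S)-3-hydroxy-2,6,6-trimethylcyclohex-1-en-1-yl]-3-methylpenta-2,4-dienoate
Product: 8 ethyl (2E,4E)-3-methyl-5-[(1R)-2,6,6-trimethylcyclohex-2-en-1-yl]penta-2,4-dienoate, via hydrazone adduct 5 (not isolated), via sulfonyl hydrazine 6 (not isolated), via allylic diazene 7 (not isolated)
Conditions: IPNBSH (N-isopropylidene-N'-2-nitrobenzenesulfonyl hydrazine, 1.3 equiv), PPh3 (1.3 equiv), DEAD (1.3 equiv), THF, 0 °C to rt; then CF3CH2OH–H2O (1:1), rt
Reagents that add atoms: none
Why: Mitsunobu displacement of the C4 oxyphosphonium by the sulfonamide nitrogen of IPNBSH goes with inversion to the 4R adduct 5, hydrolysis of its hydrazone frees hydrazine 6, loss of 2-nitrobenzenesulfinic acid gives the monoalkyl diazene 7, and 7 expels N2 in a concerted six-centre retro-ene shift that carries the N–H hydrogen to C6 while the ring alkene moves from C5=C6 to C4=C5. The closest known reaction type is the allylic diazene rearrangement (reductive 1,3-transposition of allylic alcohols), which is established for secondary cyclohexenols and for cases in which the shift takes the alkene out of conjugation. No ring is closed: the six-membered ring comes intact from 1. The one new stereocentre, C6, is set by suprafacial hydrogen delivery on the ring face that holds the C4–N bond, so that the configuration at C4 is relayed across C5 with one inversion (4S alcohol, 4R diazene, 6R product). The step needs substitution at C4 to outrun ionisation and elimination toward C3, which the electron-poor dienoate arm favours by destabilising the allyl cation, and it needs hydrogen transfer to C6 only, which the six-membered transition state secures since no other carbon is within reach. The alkene position is fixed by the mechanism and the loss of N2 pays for taking the ring alkene out of conjugation, so neither α/β/γ isomer mixtures nor a drift to the β ring should arise.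

Step 5
Reactants: 8 ethyl (2E,4E)-3-methyl-5-[(1R)-2,6,6-trimethylcyclohex-2-en-1-yl]penta-2,4-dienoate
Product: 9 (2E,4E)-3-methyl-5-[(1R)-2,6,6-trimethylcyclohex-2-en-1-yl]penta-2,4-dien-1-ol
Conditions: i-Bu2AlH (DIBAL-H, 2.3 equiv), CH2Cl2, −78 °C; aq. potassium sodium tartrate
Reagents that add atoms: none
Why: Hydride reduction of the dienoate to the allylic alcohol is non-basic and cold, so the doubly allylic C6–H and both alkene geometries should be untouched.

Step 6
Reactants: 9 (2E,4E)-3-methyl-5-[(1R)-2,6,6-trimethylcyclohex-2-en-1-yl]penta-2,4-dien-1-ol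
Product: 10 {(2E,4E)-3-methyl-5-[(1R)-2,6,6-trimethylcyclohex-2-en-1-yl]penta-2,4-dien-1-yl}triphenylphosphonium bromide
Conditions: PPh3·HBr (1.05 equiv), MeOH, 0 °C to rt, dark; precipitation with Et2O, recrystallisation (CH2Cl2/EtOAc)
Reagents that add atoms: triphenylphosphine hydrobromide, [Br-].c1ccc(cc1)[PH+](c1ccccc1)c1ccccc1
Why: Phosphonium salt formation from an allylic alcohol through the delocalised pentadienyl cation, captured by PPh3 at the primary terminus C11, is the standard entry to C15 Wittig salts of ε end groups and tolerates the ring alkene; recrystallisation should secure the 9E salt.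

Step 7
Reactants: 11 pseudoionone
Product: 12 vinyl-ψ-ionol, (4E,6E)-3,7,11-trimethyldodeca-1,4,6,10-tetraen-3-ol (racemic)
Conditions: CH2=CHMgBr (1.2 equiv), THF, −20 to 0 °C; aq. NH4Cl
Reagents that add atoms: vinylmagnesium bromide, C=C[Mg]Br
Why: Grignard 1,2-addition to the methyl ketone C9' of the dienone gives the tertiary bis-allylic alcohol, whose configuration is irrelevant because C9' becomes sp2 in the next step.

Step 8
Reactants: 12 vinyl-ψ-ionol
Product: 13 [(2E,4E,6E)-3,7,11-trimethyldodeca-2,4,6,10-tetraen-1-yl]triphenylphosphonium bromide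
Conditions: PPh3·HBr (1.05 equiv), MeOH, 0 °C to rt; recrystallisation
Reagents that add atoms: triphenylphosphine hydrobromide, [Br-].c1ccc(cc1)[PH+](c1ccccc1)c1ccccc1
Why: Ionisation of the tertiary allylic alcohol and capture of the cation by PPh3 at the primary terminus C11' (allylic transposition, as in the technical route to lycopene) should give the C15 salt, obtained all-E by recrystallisation.

Step 9
Reactants: 13 [(2E,4E,6E)-3,7,11-trimethyldodeca-2,4,6,10-tetraen-1-yl]triphenylphosphonium bromide; 14 (2E,4E,6E)-2,7-dimethylocta-2,4,6-trienedial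
Product: 16 apo-12'-lycopenal, via ψ-end ylide 15 (not isolated)
Conditions: 14 (3 equiv), NaOMe (1.05 equiv, 1 M in MeOH, added slowly), CH2Cl2, 0 °C to rt; then heptane, reflux, N2, dark
Reagents that add atoms: none
Why: Wittig reaction of the semistabilised ylide with one formyl group of the cheap symmetrical dialdehyde, kept in excess and recoverable, should stop at the mono-adduct because the product enal is less electrophilic than 14, and the Z isomer at the new bond (C11'=C12' of the target) should revert to E on heating.

Step 10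
Reactants: 10 {(2E,4E)-3-methyl-5-[(1R)-2,6,6-trimethylcyclohex-2-en-1-yl]penta-2,4-dien-1-yl}triphenylphosphonium bromide; 16 apo-12'-lycopenal
Product: 18 (6R)-ε,ψ-carotene (δ-carotene), via ε-end ylide 17 (not isolated)
Conditions: 16 (1.15 equiv), 1,2-epoxybutane–EtOH (1:1), reflux, Ar, dark; then heptane, reflux; crystallisation from CH2Cl2/MeOH
Reagents that add atoms: none
Why: Wittig reaction under near-neutral conditions (bromide opens the epoxide and the alkoxide formed makes the ylide at C11) joins C11 to C12 without any base able to remove the C6–H, as established for C15 salts of ε end groups, and the hindered 11Z isomer should isomerise to the all-E polyene on heating.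

**Compound list**
1 | β-ionone, (3E)-4-(2,6,6-trimethylcyclohex-1-en-1-yl)but-3-en-2-one | CC(=O)/C=C/C1=C(C)CCCC1(C)C | starting material
2 | 4-oxo-β-ionone, (3E)-4-(2,6,6-trimethyl-3-oxocyclohex-1-en-1-yl)but-3-en-2-one | CC(=O)/C=C/C1=C(C)C(=O)CCC1(C)C | intermediate
3 | ethyl (2E,4E)-3-methyl-5-(2,6,6-trimethyl-3-oxocyclohex-1-en-1-yl)penta-2,4-dienoate | CCOC(=O)/C=C(C)/C=C/C1=C(C)C(=O)CCC1(C)C | intermediate
4 | ethyl (2E,4E)-5-[(3S)-3-hydroxy-2,6,6-trimethylcyclohex-1-en-1-yl]-3-methylpenta-2,4-dienoate | CCOC(=O)/C=C(C)/C=C/C1=C(C)[C@@H](O)CCC1(C)C | intermediate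
5 | hydrazone adduct, ethyl (2E,4E)-3-methyl-5-{(3R)-2,6,6-trimethyl-3-[1-(2-nitrophenylsulfonyl)-2-(propan-2-ylidene)hydrazinyl]cyclohex-1-en-1-yl}penta-2,4-dienoate | CCOC(=O)/C=C(C)/C=C/C1=C(C)[C@H](N(N=C(C)C)S(=O)(=O)c2ccccc2[N+](=O)[O-])CCC1(C)C | intermediate (not isolated)
6 | sulfonyl hydrazine, ethyl (2E,4E)-3-methyl-5-{(3R)-2,6,6-trimethyl-3-[1-(2-nitrophenylsulfonyl)hydrazinyl]cyclohex-1-en-1-yl}penta-2,4-dienoate | CCOC(=O)/C=C(C)/C=C/C1=C(C)[C@H](N(N)S(=O)(=O)c2ccccc2[N+](=O)[O-])CCC1(C)C | intermediate (not isolated)
7 | allylic diazene, ethyl (2E,4E)-5-[(3R)-3-diazenyl-2,6,6-trimethylcyclohex-1-en-1-yl]-3-methylpenta-2,4-dienoate | CCOC(=O)/C=C(C)/C=C/C1=C(C)[C@H](N=N)CCC1(C)C | intermediate (not isolated)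
8 | ethyl (2E,4E)-3-methyl-5-[(1R)-2,6,6-trimethylcyclohex-2-en-1-yl]penta-2,4-dienoate | CCOC(=O)/C=C(C)/C=C/[C@H]1C(C)=CCCC1(C)C | intermediate
9 | (2E,4E)-3-methyl-5-[(1R)-2,6,6-trimethylcyclohex-2-en-1-yl]penta-2,4-dien-1-ol | OC/C=C(C)/C=C/[C@H]1C(C)=CCCC1(C)C | intermediate
10 | {(2E,4E)-3-methyl-5-[(1R)-2,6,6-trimethylcyclohex-2-en-1-yl]penta-2,4-dien-1-yl}triphenylphosphonium bromide | [Br-].c1ccccc1[P+](c1ccccc1)(c1ccccc1)C/C=C(C)/C=C/[C@H]1C(C)=CCCC1(C)C | intermediate
11 | pseudoionone, (3E,5E)-6,10-dimethylundeca-3,5,9-trien-2-one | CC(C)=CCC/C(C)=C/C=C/C(C)=O | starting material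
12 | vinyl-ψ-ionol, (4E,6E)-3,7,11-trimethyldodeca-1,4,6,10-tetraen-3-ol (racemic) | CC(C)=CCC/C(C)=C/C=C/C(C)(O)C=C | intermediate
13 | [(2E,4E,6E)-3,7,11-trimethyldodeca-2,4,6,10-tetraen-1-yl]triphenylphosphonium bromide | CC(C)=CCC/C(C)=C/C=C/C(C)=C/C[P+](c1ccccc1)(c1ccccc1)c1ccccc1.[Br-] | intermediate
14 | (2E,4E,6E)-2,7-dimethylocta-2,4,6-trienedial (C10 dialdehyde) | O=C/C(C)=C/C=C/C=C(C)/C=O | starting material
15 | ψ-end ylide, [(2E,4E,6E)-3,7,11-trimethyldodeca-2,4,6,10-tetraen-1-ylidene]triphenylphosphorane | CC(C)=CCC/C(C)=C/C=C/C(C)=C/C=P(c1ccccc1)(c1ccccc1)c1ccccc1 | intermediate (not isolated)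
16 | apo-12'-lycopenal, (2E,4E,6E,8E,10E,12E,14E)-2,7,11,15,19-pentamethylicosa-2,4,6,8,10,12,14,18-octaenal | CC(C)=CCC/C(C)=C/C=C/C(C)=C/C=C/C(C)=C/C=C/C=C(C)/C=O | intermediate
17 | ε-end ylide, {(2E,4E)-3-methyl-5-[(1R)-2,6,6-trimethylcyclohex-2-en-1-yl]penta-2,4-dien-1-ylidene}triphenylphosphorane | c1ccccc1P(c1ccccc1)(c1ccccc1)=C/C=C(C)/C=C/[C@H]1C(C)=CCCC1(C)C | intermediate (not isolated)
18 | (6R)-ε,ψ-carotene (δ-carotene), all-E | CC(C)=CCC/C(C)=C/C=C/C(C)=C/C=C/C(C)=C/C=C/C=C(C)/C=C/C=C(C)/C=C/[C@H]1C(C)=CCCC1(C)C | target

Total step count: 10. Longest linear sequence: 7 steps (steps 1 to 6, then step 10); steps 7 to 9 form the second branch.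

**Steps most likely to fail**

Step 4. The activated C4 alcohol may eliminate toward C3 or ionise before nitrogen arrives, so that material is lost as a ring diene or the 4S information is eroded. The fallback sets out from 4. Methyl chloroformate and pyridine would give the (3S)-methyl carbonate F1. With Pd(OAc)2 and PBu3 (reduced in the flask to zerovalent palladium) and triethylammonium formate in THF, F1 should ionise with inversion to a π-allyl palladium formate. After loss of CO2, hydride should pass from the metal face to the more substituted allyl terminus C6, anti to the departed oxygen and therefore in the same 6R sense. The fallback comes back to the route at 8.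

Step 3. Facial selectivity of hydride delivery may be poor for a cyclohexenone that carries a long unsaturated arm at C6. The fallback sets out from 3. Reduction with NaBH4 and CeCl3·7H2O in MeOH (Luche reduction) would give the racemic allylic alcohol F2. Candida antarctica lipase B with vinyl acetate should then acetylate the R enantiomer, by the usual empirical rule for secondary alcohols, to the (3R)-acetate F3, leaving the 3S alcohol, which is separated on silica. The fallback comes back to the route at 4.

Step 2. The phosphonate anion may add in conjugate fashion to the doubly activated diene of 2 or attack the ring carbonyl, and E selectivity at C9=C10 may be incomplete. The fallback sets out from 1. β-Ionone would first be olefinated with triethyl phosphonoacetate and NaH to ethyl (2E,4E)-β-ionylideneacetate F4, so that no ring carbonyl is present during the olefination. The C4 methylene of F4 would then be oxidised with CrO3 and 3,5-dimethylpyrazole in CH2Cl2 at −20 °C. The fallback comes back to the route at 3.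

**Further compounds**
F1 | step 4 | ethyl (2E,4E)-5-[(3S)-3-(methoxycarbonyloxy)-2,6,6-trimethylcyclohex-1-en-1-yl]-3-methylpenta-2,4-dienoate | CCOC(=O)/C=C(C)/C=C/C1=C(C)[C@@H](OC(=O)OC)CCC1(C)C
F2 | step 3 | ethyl (2E,4E)-5-(3-hydroxy-2,6,6-trimethylcyclohex-1-en-1-yl)-3-methylpenta-2,4-dienoate (racemic) | CCOC(=O)/C=C(C)/C=C/C1=C(C)C(O)CCC1(C)C
F3 | step 3 | ethyl (2E,4E)-5-[(3R)-3-acetoxy-2,6,6-trimethylcyclohex-1-en-1-yl]-3-methylpenta-2,4-dienoate | CCOC(=O)/C=C(C)/C=C/C1=C(C)[C@H](OC(C)=O)CCC1(C)C
F4 | step 2 | ethyl (2E,4E)-3-methyl-5-(2,6,6-trimethylcyclohex-1-en-1-yl)penta-2,4-dienoate (ethyl β-ionylideneacetate) | CCOC(=O)/C=C(C)/C=C/C1=C(C)CCCC1(C)C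
A1 | direct plan | geranyl phenyl sulfone, (2E)-3,7-dimethylocta-2,6-dien-1-yl phenyl sulfone | CC(C)=CCC/C(C)=C/CS(=O)(=O)c1ccccc1
A2 | direct plan | (R)-α-cyclogeranyl phenyl sulfone, {[(1R)-2,6,6-trimethylcyclohex-2-en-1-yl]methanesulfonyl}benzene | O=S(=O)(C[C@H]1C(C)=CCCC1(C)C)c1ccccc1
A3 | direct plan | crocetin dialdehyde, all-E 8,8'-diapocarotene-8,8'-dial | O=C/C(C)=C/C=C/C(C)=C/C=C/C=C(C)/C=C/C=C(C)/C=O
A4 | direct plan | apo-8'-lycopenal, all-E 8'-apo-ψ-caroten-8'-al | CC(C)=CCC/C(C)=C/C=C/C(C)=C/C=C/C(C)=C/C=C/C=C(C)/C=C/C=C(C)/C=O
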